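**Assumption:** the target has no stereocentre and is achiral, so there is no enantiomer to control. The racemic intermediates 9 and 11 lose their stereocentres before they can matter.

## Retrosynthetic overview

1. Target 13 ← flavonol 12 by removal of four MOM ethers; the 4'-OMe is already in place.
2. Ring C (the pyranone) is the only ring built: 12 ← 2'-hydroxychalcone 10 by Algar–Flynn–Oyamada oxidative cyclisation (O1–C2 bond and 3-OH together).
3. Chalcone 10 ← Claisen–Schmidt aldol condensation of ring A ketone 3 with ring B aldehyde 8 (the key C–C bond).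
4. Ketone 3 ← phloroacetophenone 1 (nuclear C-dimethylation, then bis-MOM protection).
5. Aldehyde 8 ← methyl gallate 4 (4-O-methylation, bis-MOM protection, ester → CH2OH → CHO).

## Route

**Step 1**
Reactants: 1 1-(2,4,6-trihydroxyphenyl)ethanone (phloroacetophenone)
Product: 2 1-(2,4,6-trihydroxy-3,5-dimethylphenyl)ethanone
Conditions: NaOMe (3 equiv), MeI (2.1 equiv, slow addition), MeOH, 0 °C → rt; dilute HCl work-up, chromatography
Reagents that add atoms: iodomethane, CI
Why: Nuclear C-methylation of the phloroglucinol polyphenoxide (ambident enolate alkylation) puts methyl on the two free ring carbons, and the limited MeI charge keeps gem-dimethylation down.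

**Step 2**
Reactants: 2 1-(2,4,6-trihydroxy-3,5-dimethylphenyl)ethanone
Product: 3 1-[2-hydroxy-4,6-bis(methoxymethoxy)-3,5-dimethylphenyl]ethanone
Conditions: MOMCl (2.2 equiv), iPr2NEt (2.6 equiv), CH2Cl2, 0 °C → rt
Reagents that add atoms: chloromethyl methyl ether, COCCl
Why: Williamson-type O-alkylation with a hard electrophile stops at the bis-ether because the last ortho OH is locked in a hydrogen bond to the ketone.

**Step 3**
Reactants: 4 methyl 3,4,5-trihydroxybenzoate (methyl gallate)
Product: 5 methyl 3,5-dihydroxy-4-methoxybenzoate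
Conditions: MeI (1.05 equiv), KHCO3 (1.1 equiv), DMF, rt, 24–48 h
Reagents that add atoms: iodomethane, CI
Why: Regioselective Williamson ether synthesis, since only the 4-OH para to the ester is acidic enough to be deprotonated by the weak base.

**Step 4**
Reactants: 5 methyl 3,5-dihydroxy-4-methoxybenzoate
Product: 6 methyl 4-methoxy-3,5-bis(methoxymethoxy)benzoate
Conditions: MOMCl (2.5 equiv), iPr2NEt (3 equiv), CH2Cl2, 0 °C → rt
Reagents that add atoms: chloromethyl methyl ether, COCCl
Why: Straightforward MOM acetal protection of both remaining phenols (O-alkylation), giving groups stable to hydride, base and peroxide.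

**Step 5**
Reactants: 6 methyl 4-methoxy-3,5-bis(methoxymethoxy)benzoate
Product: 7 [4-methoxy-3,5-bis(methoxymethoxy)phenyl]methanol
Conditions: LiAlH4, THF, 0 °C → rt; aqueous quench
Reagents that add atoms: none
Why: Hydride reduction of the ester to the benzylic alcohol, with the MOM and methyl ethers inert.

**Step 6**
Reactants: 7 [4-methoxy-3,5-bis(methoxymethoxy)phenyl]methanol
Product: 8 4-methoxy-3,5-bis(methoxymethoxy)benzaldehyde
Conditions: activated MnO2 (10 equiv), CH2Cl2, rt
Reagents that add atoms: none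
Why: Selective benzylic alcohol oxidation that stops at the aldehyde under neutral conditions harmless to MOM ethers.

**Step 7**
Reactants: 3 1-[2-hydroxy-4,6-bis(methoxymethoxy)-3,5-dimethylphenyl]ethanone; 8 4-methoxy-3,5-bis(methoxymethoxy)benzaldehyde
Product: 10 (E)-1-[2-hydroxy-4,6-bis(methoxymethoxy)-3,5-dimethylphenyl]-3-[4-methoxy-3,5-bis(methoxymethoxy)phenyl]prop-2-en-1-one, via β-hydroxy ketone 9 (not isolated)
Conditions: KOH (50% aq, excess), EtOH, rt, 24–48 h; neutralise cold with AcOH
Reagents that add atoms: none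
Why: Claisen–Schmidt aldol condensation of the methyl ketone enolate with the non-enolisable aldehyde, followed by E1cB loss of water from racemic 9 to the conjugated E-enone.

**Step 8**
Reactants: 10 (E)-1-[2-hydroxy-4,6-bis(methoxymethoxy)-3,5-dimethylphenyl]-3-[4-methoxy-3,5-bis(methoxymethoxy)phenyl]prop-2-en-1-one
Product: 12 3-hydroxy-2-[4-methoxy-3,5-bis(methoxymethoxy)phenyl]-5,7-bis(methoxymethoxy)-6,8-dimethyl-4H-chromen-4-one, via trans-dihydroflavonol 11 (not isolated)
Conditions: 30% H2O2 (5 equiv), 2 M NaOH aq, MeOH/THF, 0 °C → rt; AcOH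
Reagents that add atoms: hydrogen peroxide, OO
Why: Algar–Flynn–Oyamada reaction, in which the 2'-phenoxide closes ring C with oxygenation at the α-carbon to give racemic 11, which alkaline peroxide dehydrogenates in the same pot to the flavonol.

**Step 9**
Reactants: 12 3-hydroxy-2-[4-methoxy-3,5-bis(methoxymethoxy)phenyl]-5,7-bis(methoxymethoxy)-6,8-dimethyl-4H-chromen-4-one
Product: 13 2-(3,5-dihydroxy-4-methoxyphenyl)-3,5,7-trihydroxy-6,8-dimethyl-4H-chromen-4-one (6,8-di-C-methylmyricetin 4'-methyl ether)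
Conditions: conc. HCl (few equiv), MeOH/THF, 55 °C
Reagents that add atoms: none
Why: Acid-catalysed acetal exchange (MOM deprotection) frees all four phenols, while the aryl methyl ether and the flavonol core are stable to methanolic HCl.

## Compound list

1 | 1-(2,4,6-trihydroxyphenyl)ethanone (phloroacetophenone) | CC(=O)c1c(O)cc(O)cc1O | starting material
2 | 1-(2,4,6-trihydroxy-3,5-dimethylphenyl)ethanone | CC(=O)c1c(O)c(C)c(O)c(C)c1O | intermediate
3 | 1-[2-hydroxy-4,6-bis(methoxymethoxy)-3,5-dimethylphenyl]ethanone | CC(=O)c1c(O)c(C)c(OCOC)c(C)c1OCOC | intermediate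
4 | methyl 3,4,5-trihydroxybenzoate (methyl gallate) | COC(=O)c1cc(O)c(O)c(O)c1 | starting material
5 | methyl 3,5-dihydroxy-4-methoxybenzoate | COC(=O)c1cc(O)c(OC)c(O)c1 | intermediate
6 | methyl 4-methoxy-3,5-bis(methoxymethoxy)benzoate | COC(=O)c1cc(OCOC)c(OC)c(OCOC)c1 | intermediate
7 | [4-methoxy-3,5-bis(methoxymethoxy)phenyl]methanol | OCc1cc(OCOC)c(OC)c(OCOC)c1 | intermediate
8 | 4-methoxy-3,5-bis(methoxymethoxy)benzaldehyde | O=Cc1cc(OCOC)c(OC)c(OCOC)c1 | intermediate
9 | 3-hydroxy-1-[2-hydroxy-4,6-bis(methoxymethoxy)-3,5-dimethylphenyl]-3-[4-methoxy-3,5-bis(methoxymethoxy)phenyl]propan-1-one (racemic, one stereocentre, drawn without configuration) | COCOc1c(C)c(O)c(C(=O)CC(O)c2cc(OCOC)c(OC)c(OCOC)c2)c(OCOC)c1C | intermediate (not isolated)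
10 | (E)-1-[2-hydroxy-4,6-bis(methoxymethoxy)-3,5-dimethylphenyl]-3-[4-methoxy-3,5-bis(methoxymethoxy)phenyl]prop-2-en-1-one | COCOc1c(C)c(O)c(C(=O)/C=C/c2cc(OCOC)c(OC)c(OCOC)c2)c(OCOC)c1C | intermediate
11 | rac-(2R,3R)-3-hydroxy-2-[4-methoxy-3,5-bis(methoxymethoxy)phenyl]-5,7-bis(methoxymethoxy)-6,8-dimethylchroman-4-one (racemic trans; one enantiomer drawn) | COCOc1cc([C@@H]2[C@@H](O)C(=O)c3c(OCOC)c(C)c(OCOC)c(C)c3O2)cc(OCOC)c1OC | intermediate (not isolated)
12 | 3-hydroxy-2-[4-methoxy-3,5-bis(methoxymethoxy)phenyl]-5,7-bis(methoxymethoxy)-6,8-dimethyl-4H-chromen-4-one | COCOc1cc(-c2oc3c(C)c(OCOC)c(C)c(OCOC)c3c(=O)c2O)cc(OCOC)c1OC | intermediate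
13 | 2-(3,5-dihydroxy-4-methoxyphenyl)-3,5,7-trihydroxy-6,8-dimethyl-4H-chromen-4-one | COc1c(O)cc(-c2oc3c(C)c(O)c(C)c(O)c3c(=O)c2O)cc1O | target

## Step count and risks

Total steps: 9. Longest linear sequence: 7 steps (4 → 5 → 6 → 7 → 8 → 10 → 12 → 13, steps 3–9).

**Step 8 (most likely to fail).** The 6'-alkoxy group, buttressed by the 5'-methyl, twists the enone and can divert the reaction to the aurone. Fallback: set out from chalcone 10 and separate epoxidation from ring closure. Cap the 2'-OH (NaH, MOMCl, DMF, 0 °C) to give (E)-1-[2,4,6-tris(methoxymethoxy)-3,5-dimethylphenyl]-3-[4-methoxy-3,5-bis(methoxymethoxy)phenyl]prop-2-en-1-one F1. Weitz–Scheffer epoxidation (30% H2O2, NaOH aq, MeOH/THF) gives the racemic trans-epoxide rac-[(2S,3R)-3-[4-methoxy-3,5-bis(methoxymethoxy)phenyl]oxiran-2-yl][2,4,6-tris(methoxymethoxy)-3,5-dimethylphenyl]methanone F2. HCl in MeOH at 55 °C removes all five MOM groups, and the freed ortho OH opens the epoxide at the benzylic carbon (6-endo) to give rac-(2R,3R)-2-(3,5-dihydroxy-4-methoxyphenyl)-3,5,7-trihydroxy-6,8-dimethylchroman-4-one F3. Dehydrogenation (I2, KOAc, AcOH, reflux) then gives 13, so the fallback rejoins the route at 13 and replaces steps 8 and 9.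

**Step 1.** Mono-, di- and tri-C-methylated products plus O-methyl ethers can form together and are hard to separate. Fallback: set out from 1 and introduce the two carbons by a double Mannich aminomethylation (37% aq CH2O, 40% aq Me2NH, EtOH, 0 °C → rt) to give 1-{3,5-bis[(dimethylamino)methyl]-2,4,6-trihydroxyphenyl}ethanone F4. Hydrogenolysis of both benzylic C–N bonds (H2, Pd/C, AcOH, 60 °C) then gives 2, where the route resumes. Aminomethylation cannot over-alkylate a ring carbon, which removes the gem-dimethyl problem.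

**Step 3.** Some 3-O-methyl and di-O-methyl gallate may accompany the 4-O-methyl product. Fallback: set out from 4 and peracetylate (Ac2O, pyridine, rt) to methyl 3,4,5-triacetoxybenzoate F5. Treatment with MeI and K2CO3 in refluxing acetone cleaves only the most labile 4-acetate (para to the ester) and methylates the phenoxide in situ, giving methyl 3,5-diacetoxy-4-methoxybenzoate F6. Mild methanolysis (catalytic K2CO3, MeOH, rt) removes the two remaining acetates and gives 5, where the route resumes.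

## Further compounds

F1 | step 8 | (E)-1-[2,4,6-tris(methoxymethoxy)-3,5-dimethylphenyl]-3-[4-methoxy-3,5-bis(methoxymethoxy)phenyl]prop-2-en-1-one | COCOc1c(C)c(OCOC)c(C(=O)/C=C/c2cc(OCOC)c(OC)c(OCOC)c2)c(OCOC)c1C
F2 | step 8 | rac-[(2S,3R)-3-[4-methoxy-3,5-bis(methoxymethoxy)phenyl]oxiran-2-yl][2,4,6-tris(methoxymethoxy)-3,5-dimethylphenyl]methanone (racemic trans; one enantiomer drawn) | COCOc1c(C)c(OCOC)c(C(=O)[C@H]2O[C@@H]2c3cc(OCOC)c(OC)c(OCOC)c3)c(OCOC)c1C
F3 | step 8 | rac-(2R,3R)-2-(3,5-dihydroxy-4-methoxyphenyl)-3,5,7-trihydroxy-6,8-dimethylchroman-4-one (racemic trans; one enantiomer drawn) | COc1c(O)cc([C@@H]2[C@@H](O)C(=O)c3c(O)c(C)c(O)c(C)c3O2)cc1O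
F4 | step 1 | 1-{3,5-bis[(dimethylamino)methyl]-2,4,6-trihydroxyphenyl}ethanone | CC(=O)c1c(O)c(CN(C)C)c(O)c(CN(C)C)c1O
F5 | step 3 | methyl 3,4,5-triacetoxybenzoate | COC(=O)c1cc(OC(C)=O)c(OC(C)=O)c(OC(C)=O)c1
F6 | step 3 | methyl 3,5-diacetoxy-4-methoxybenzoate | COC(=O)c1cc(OC(C)=O)c(OC)c(OC(C)=O)c1
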